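**Strategy.** The two perhydro-1-benzoxepine halves share one trans-fused (5aS,9aS) oxepane–cyclohexane core with the C5a methyl, and the C6–CH2–CH2–C6′ bridge links carbons that each sit next to a carbonyl-level centre (C7, C7′). The target is therefore cut at the central CH2–CH2 bond into two copies of one 6-methylene-7-keto monomer. In the key step a primary radical at the C6′ methylene of a selenide donor (C7′ already the methyl carbinol) adds to the exo-methylene terminus of the C3-silylated enone acceptor, forging the bridge and C6 without closing a ring. The monomer arises from conjugate addition, reagent-controlled epoxidation and 7-endo epoxide opening.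

Key step: step 12

Remark on the chemistry (assumption): the (S)-carbinol of step 1 is assigned to the (R)-oxazaborolidine and the (S)-epoxide of step 7 to the L-fructose-derived ketone; if either sense proves opposite, the enantiomeric catalyst is used.

Step 1
Reactants: 1 2-methylcyclohex-2-en-1-one
Product: 2 (S)-2-methylcyclohex-2-en-1-ol
Conditions: (R)-2-methyl-CBS-oxazaborolidine (0.1 equiv), BH3·SMe2, THF, −20 °C; MeOH quench
Reagents that add atoms: none
Why: Corey–Bakshi–Shibata reduction, in which the oxazaborolidine binds the ketone with the alkene arm as the large group and delivers hydride to one face, sets the carbinol centre (later C9a) as S.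

Step 2
Reactants: 2 (S)-2-methylcyclohex-2-en-1-ol
Product: 3 (S)-tert-butyldimethyl[(2-methylcyclohex-2-en-1-yl)oxy]silane
Conditions: TBSCl, imidazole, DMF, rt
Reagents that add atoms: tert-butyldimethylsilyl chloride, CC(C)(C)[Si](C)(C)Cl
Why: Routine silylation of a secondary allylic alcohol; the bulky silyl ether later directs the organocopper reagent to the opposite face.

Step 3
Reactants: 3 (S)-tert-butyldimethyl[(2-methylcyclohex-2-en-1-yl)oxy]silane
Product: 4 (S)-4-[(tert-butyldimethylsilyl)oxy]-3-methylcyclohex-2-en-1-one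
Conditions: Rh2(cap)4 (1 mol %), t-BuOOH (aq.), K2CO3, CH2Cl2, rt
Reagents that add atoms: tert-butyl hydroperoxide, CC(C)(C)OO
Why: Rhodium-catalysed allylic oxidation attacks the ring CH2 next to the unsubstituted alkene carbon and gives the transposed enone without touching the carbinol centre.

Step 4
Reactants: 4 (S)-4-[(tert-butyldimethylsilyl)oxy]-3-methylcyclohex-2-en-1-one; 5 5-bromo-2-methylpent-2-ene; 6 Eschenmoser's salt (N,N-dimethylmethyleneiminium iodide)
Product: 10 (3S,4S)-4-[(tert-butyldimethylsilyl)oxy]-2-[(dimethylamino)methyl]-3-methyl-3-(4-methylpent-3-en-1-yl)cyclohexan-1-one (C2 epimers), via homoprenylmagnesium bromide 7 (not isolated), via trimethylsilyl enol ether 8 (not isolated), via lithium enolate 9 (not isolated)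
Conditions: 5, Mg, THF, rt; then 4, CuBr·SMe2 (0.2 equiv), TMSCl, THF, −78 to −40 °C; volatiles removed; MeLi, THF, 0 °C; then 6, −78 °C to rt
Reagents that add atoms: none
Why: Copper-catalysed 1,4-addition of the Grignard reagent, accelerated by TMSCl, builds the quaternary carbon (later C5a) anti to the neighbouring silyloxy group, and the regiodefined enolate released from the silyl enol ether by MeLi is aminomethylated at C2 (Mannich reaction).

Step 5
Reactants: 10 (3S,4S)-4-[(tert-butyldimethylsilyl)oxy]-2-[(dimethylamino)methyl]-3-methyl-3-(4-methylpent-3-en-1-yl)cyclohexan-1-one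
Product: 12 (3S,4S)-4-[(tert-butyldimethylsilyl)oxy]-3-methyl-2-methylidene-3-(4-methylpent-3-en-1-yl)cyclohexan-1-one, via quaternary trimethylammonium iodide 11 (not isolated)
Conditions: MeI, CH2Cl2, rt; then sat. aq. NaHCO3, rt
Reagents that add atoms: none
Why: Quaternisation turns the amine into a leaving group and mild base triggers E1cB (Hofmann-type) elimination to the exo-methylene ketone, which cannot migrate into the ring because the neighbouring carbon is quaternary.

Step 6
Reactants: 12 (3S,4S)-4-[(tert-butyldimethylsilyl)oxy]-3-methyl-2-methylidene-3-(4-methylpent-3-en-1-yl)cyclohexan-1-one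
Product: 13 (3S,4S)-4-hydroxy-3-methyl-2-methylidene-3-(4-methylpent-3-en-1-yl)cyclohexan-1-one
Conditions: aq. HF (48%), MeCN, 0 °C to rt
Reagents that add atoms: none
Why: Aqueous HF cleaves the hindered secondary silyl ether while enone and trisubstituted alkene are inert, so that the later epoxide never meets fluoride or strong acid with the oxygen still masked.

Step 7
Reactants: 13 (3S,4S)-4-hydroxy-3-methyl-2-methylidene-3-(4-methylpent-3-en-1-yl)cyclohexan-1-one
Product: 14 (3S,4S)-3-{2-[(2S)-3,3-dimethyloxiran-2-yl]ethyl}-4-hydroxy-3-methyl-2-methylidenecyclohexan-1-one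
Conditions: L-fructose-derived Shi ketone (0.3 equiv), Oxone (KHSO5), K2CO3, Bu4NHSO4, MeCN/CH2(OMe)2/aq. Na2B4O7 buffer, 0 °C
Reagents that add atoms: potassium peroxymonosulfate, [K+].[O-]S(=O)(=O)OO
Why: Shi epoxidation: the electrophilic chiral dioxirane selects the electron-rich trisubstituted alkene over the electron-poor enone, and the catalyst enantiomer fixes the epoxide CH (later C3) as S.

Step 8
Reactants: 14 (3S,4S)-3-{2-[(2S)-3,3-dimethyloxiran-2-yl]ethyl}-4-hydroxy-3-methyl-2-methylidenecyclohexan-1-one
Product: 15 (3S,5aS,9aS)-3-hydroxy-2,2,5a-trimethyl-6-methylideneoctahydro-1-benzoxepin-7(2H)-one (trans-fused monomer)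
Conditions: (+)-camphorsulfonic acid (0.1 equiv), CH2Cl2, 0 °C
Reagents that add atoms: none
Why: A protonated trisubstituted epoxide opens at its tertiary carbon, so the ring hydroxyl should close the oxepane in the 7-endo mode in preference to 6-exo attack; the trans fusion is already set by the two ring stereocentres and C3 keeps its configuration because only the achiral CMe2 carbon is attacked.

Step 9
Reactants: 15 (3S,5aS,9aS)-3-hydroxy-2,2,5a-trimethyl-6-methylideneoctahydro-1-benzoxepin-7(2H)-one
Product: 16 (3S,5aS,9aS)-2,2,5a-trimethyl-6-methylidene-3-[(triethylsilyl)oxy]octahydro-1-benzoxepin-7(2H)-one (acceptor)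
Conditions: Et3SiOTf, 2,6-lutidine, CH2Cl2, −78 °C
Reagents that add atoms: triethylsilyl trifluoromethanesulfonate, CC[Si](CC)(CC)OS(=O)(=O)C(F)(F)F
Why: The silyl triflate caps the neopentyl-type C3 alcohol at low temperature faster than the ketone enolises; triethylsilyl is chosen because it must later leave from this hindered site under conditions that spare a tertiary acetate.

Step 10
Reactants: 15 (3S,5aS,9aS)-3-hydroxy-2,2,5a-trimethyl-6-methylideneoctahydro-1-benzoxepin-7(2H)-one
Product: 17 (3S,5aS,6S,9aS)-3-hydroxy-2,2,5a-trimethyl-6-[(phenylselanyl)methyl]octahydro-1-benzoxepin-7(2H)-one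
Conditions: PhSeH, Et3N (cat.), CH2Cl2, 0 °C to rt
Reagents that add atoms: benzeneselenol, [SeH]c1ccccc1
Why: Base-catalysed conjugate addition of the soft selenol to the exo-methylene ketone is reversible, and protonation with equilibration at C6 leaves the CH2SePh group equatorial with the C6 hydrogen axial, anti to the axial C5a methyl.

Step 11
Reactants: 17 (3S,5aS,6S,9aS)-3-hydroxy-2,2,5a-trimethyl-6-[(phenylselanyl)methyl]octahydro-1-benzoxepin-7(2H)-one
Product: 18 (3S,5aS,6S,7R,9aS)-2,2,5a,7-tetramethyl-6-[(phenylselanyl)methyl]decahydro-1-benzoxepine-3,7-diol (donor)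
Conditions: MeLi, CeCl3, THF, −78 °C; aq. NH4Cl
Reagents that add atoms: methyllithium, [Li]C
Why: The weakly basic organocerium reagent adds to the ketone without enolisation or retro-Michael loss of selenolate, and it enters along the equatorial trajectory because the axial one is blocked by the syn-axial C5a methyl, giving the axial C7 hydroxyl (7R).

Step 12
Reactants: 16 (3S,5aS,9aS)-2,2,5a-trimethyl-6-methylidene-3-[(triethylsilyl)oxy]octahydro-1-benzoxepin-7(2H)-one; 18 (3S,5aS,6S,7R,9aS)-2,2,5a,7-tetramethyl-6-[(phenylselanyl)methyl]decahydro-1-benzoxepine-3,7-diol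
Product: 20 (3S,5aS,6S,9aS)-6-{2-[(3S,5aS,6S,7R,9aS)-3,7-dihydroxy-2,2,5a,7-tetramethyldecahydro-1-benzoxepin-6-yl]ethyl}-2,2,5a-trimethyl-3-[(triethylsilyl)oxy]octahydro-1-benzoxepin-7(2H)-one, via C6-epimeric adduct mixture 19 (not isolated)
Conditions: 16 (2 equiv), (Me3Si)3SiH and AIBN added slowly, PhMe, 80 °C; then K2CO3, MeOH, rt
Reagents that add atoms: none
Why: The silyl radical from (Me3Si)3SiH/AIBN abstracts the phenylselanyl group of 18 and releases a nucleophilic primary radical at the C6′ methylene, which adds to the unsubstituted terminus of the electron-poor exo-methylene ketone 16; the tertiary α-keto radical then takes hydrogen from the silane and carries the chain (Giese reaction, intermolecular radical conjugate addition). No ring is closed: two finished bicycles are joined through the new CH2–CH2 bond. The new C6 centre arises by hydrogen transfer to the face opposite the axial C5a methyl and is then driven by K2CO3/MeOH to the equatorial bridge with axial C6–H, the thermodynamic arrangement next to the C7 ketone. Cross-addition has to outrun direct reduction of the radical, which is secured by the polarity match, the excess of acceptor and slow addition of a comparatively slow hydrogen donor. The free hydroxyls and the silyl ether are inert to these conditions, and the radical has no β-leaving group because C7′ is already a saturated carbinol. The exo-methylene terminus is the only unhindered site between two quaternary neighbours, where a polar enolate alkylation would be unreliable.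

Step 13
Reactants: 20 coupled keto diol
Product: 21 (3S,5aS,6S,7R,9aS)-2,2,5a,7-tetramethyl-6-{2-[(3S,5aS,6R,9aS)-2,2,5a-trimethyl-7-methylidene-3-[(triethylsilyl)oxy]decahydro-1-benzoxepin-6-yl]ethyl}decahydro-1-benzoxepine-3,7-diol
Conditions: Ph3PCH3Br, KOtBu (excess), PhMe, 90 °C
Reagents that add atoms: methyltriphenylphosphonium bromide, C[P+](c1ccccc1)(c1ccccc1)c1ccccc1.[Br-]
Why: Wittig methylenation with excess ylide (the two hydroxyls ride along as alkoxides) converts the hindered C7 ketone into the exocyclic alkene, and any base-induced epimerisation at C6 returns to the equatorial isomer already present.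

Step 14
Reactants: 21 methylidene diol
Product: 22 (5aS,6S,7R,9aS)-7-hydroxy-2,2,5a,7-tetramethyl-6-{2-[(3S,5aS,6R,9aS)-2,2,5a-trimethyl-7-methylidene-3-[(triethylsilyl)oxy]decahydro-1-benzoxepin-6-yl]ethyl}octahydro-1-benzoxepin-3(2H)-one
Conditions: Dess–Martin periodinane, NaHCO3, CH2Cl2, rt
Reagents that add atoms: none
Why: Dess–Martin oxidation converts the only secondary alcohol (C3′) into the oxepanone and cannot oxidise the tertiary C7′ alcohol, while the buffered medium spares the silyl ether and the alkene.

Step 15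
Reactants: 22 oxepanone tertiary alcohol
Product: 23 (5aS,6S,7R,9aS)-2,2,5a,7-tetramethyl-3-oxo-6-{2-[(3S,5aS,6R,9aS)-2,2,5a-trimethyl-7-methylidene-3-[(triethylsilyl)oxy]decahydro-1-benzoxepin-6-yl]ethyl}decahydro-1-benzoxepin-7-yl acetate
Conditions: Ac2O, DMAP, Et3N, CH2Cl2, 40 °C
Reagents that add atoms: acetic anhydride, CC(=O)OC(C)=O
Why: DMAP-catalysed acylation under forcing but non-acidic conditions esterifies the hindered axial tertiary alcohol with retention, while the silyl ether and the acid-sensitive exocyclic alkene stay intact.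

Step 16
Reactants: 23 silylated acetate
Product: 24 (5aS,6S,7R,9aS)-6-{2-[(3S,5aS,6R,9aS)-3-hydroxy-2,2,5a-trimethyl-7-methylidenedecahydro-1-benzoxepin-6-yl]ethyl}-2,2,5a,7-tetramethyl-3-oxodecahydro-1-benzoxepin-7-yl acetate (CNP0148623.1)
Conditions: HF·pyridine, pyridine, THF, 0 °C to rt
Reagents that add atoms: none
Why: Buffered HF·pyridine removes the triethylsilyl ether from C3, and the tertiary acetate, the ketone and the exocyclic alkene are stable to it.

**Compound list**

1 | 2-methylcyclohex-2-en-1-one | CC1=CCCCC1=O | starting material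
2 | (S)-2-methylcyclohex-2-en-1-ol | CC1=CCCC[C@@H]1O | intermediate
3 | (S)-tert-butyldimethyl[(2-methylcyclohex-2-en-1-yl)oxy]silane | CC1=CCCC[C@@H]1O[Si](C)(C)C(C)(C)C | intermediate
4 | (S)-4-[(tert-butyldimethylsilyl)oxy]-3-methylcyclohex-2-en-1-one | O=C1C=C(C)[C@@H](O[Si](C)(C)C(C)(C)C)CC1 | intermediate
5 | 5-bromo-2-methylpent-2-ene (homoprenyl bromide) | CC(C)=CCCBr | starting material
6 | Eschenmoser's salt (N,N-dimethylmethyleneiminium iodide) | C=[N+](C)C.[I-] | starting material
7 | (4-methylpent-3-en-1-yl)magnesium bromide | CC(C)=CCC[Mg]Br | intermediate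
8 | {[(3S,4S)-4-[(tert-butyldimethylsilyl)oxy]-3-methyl-3-(4-methylpent-3-en-1-yl)cyclohex-1-en-1-yl]oxy}trimethylsilane | C[Si](C)(C)OC1=C[C@](C)(CCC=C(C)C)[C@@H](O[Si](C)(C)C(C)(C)C)CC1 | intermediate
9 | lithium (3S,4S)-4-[(tert-butyldimethylsilyl)oxy]-3-methyl-3-(4-methylpent-3-en-1-yl)cyclohex-1-en-1-olate | [Li]OC1=C[C@](C)(CCC=C(C)C)[C@@H](O[Si](C)(C)C(C)(C)C)CC1 | intermediate
10 | (3S,4S)-4-[(tert-butyldimethylsilyl)oxy]-2-[(dimethylamino)methyl]-3-methyl-3-(4-methylpent-3-en-1-yl)cyclohexan-1-one (C2 epimers) | CN(C)CC1C(=O)CC[C@H](O[Si](C)(C)C(C)(C)C)[C@@]1(C)CCC=C(C)C | intermediate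
11 | N-methyl quaternary ammonium iodide of 10 | C[N+](C)(C)CC1C(=O)CC[C@H](O[Si](C)(C)C(C)(C)C)[C@@]1(C)CCC=C(C)C.[I-] | intermediate
12 | (3S,4S)-4-[(tert-butyldimethylsilyl)oxy]-3-methyl-2-methylidene-3-(4-methylpent-3-en-1-yl)cyclohexan-1-one | C=C1C(=O)CC[C@H](O[Si](C)(C)C(C)(C)C)[C@@]1(C)CCC=C(C)C | intermediate
13 | (3S,4S)-4-hydroxy-3-methyl-2-methylidene-3-(4-methylpent-3-en-1-yl)cyclohexan-1-one | C=C1C(=O)CC[C@H](O)[C@@]1(C)CCC=C(C)C | intermediate
14 | (3S,4S)-3-{2-[(2S)-3,3-dimethyloxiran-2-yl]ethyl}-4-hydroxy-3-methyl-2-methylidenecyclohexan-1-one | C=C1C(=O)CC[C@H](O)[C@@]1(C)CC[C@@H]1OC1(C)C | intermediate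
15 | (3S,5aS,9aS)-3-hydroxy-2,2,5a-trimethyl-6-methylideneoctahydro-1-benzoxepin-7(2H)-one | C=C1C(=O)CC[C@@H]2OC(C)(C)[C@@H](O)CC[C@@]12C | intermediate
16 | (3S,5aS,9aS)-2,2,5a-trimethyl-6-methylidene-3-[(triethylsilyl)oxy]octahydro-1-benzoxepin-7(2H)-one | C=C1C(=O)CC[C@@H]2OC(C)(C)[C@@H](O[Si](CC)(CC)CC)CC[C@@]12C | intermediate
17 | (3S,5aS,6S,9aS)-3-hydroxy-2,2,5a-trimethyl-6-[(phenylselanyl)methyl]octahydro-1-benzoxepin-7(2H)-one | O=C1CC[C@@H]2OC(C)(C)[C@@H](O)CC[C@@]2(C)[C@@H]1C[Se]c1ccccc1 | intermediate
18 | (3S,5aS,6S,7R,9aS)-2,2,5a,7-tetramethyl-6-[(phenylselanyl)methyl]decahydro-1-benzoxepine-3,7-diol | c1ccccc1[Se]C[C@H]1[C@]2(C)CC[C@H](O)C(C)(C)O[C@H]2CC[C@@]1(C)O | intermediate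
19 | crude coupling product, mixture at C6 | O=C1CC[C@@H]2OC(C)(C)[C@@H](O[Si](CC)(CC)CC)CC[C@@]2(C)C1CC[C@H]1[C@]2(C)CC[C@H](O)C(C)(C)O[C@H]2CC[C@@]1(C)O | intermediate
20 | coupled keto diol, (6S) equatorial bridge, 3-O-triethylsilyl | O=C1CC[C@@H]2OC(C)(C)[C@@H](O[Si](CC)(CC)CC)CC[C@@]2(C)[C@@H]1CC[C@H]1[C@]2(C)CC[C@H](O)C(C)(C)O[C@H]2CC[C@@]1(C)O | intermediate
21 | 7-methylidene diol, 3-O-triethylsilyl | C=C1CC[C@@H]2OC(C)(C)[C@@H](O[Si](CC)(CC)CC)CC[C@@]2(C)[C@@H]1CC[C@H]1[C@]2(C)CC[C@H](O)C(C)(C)O[C@H]2CC[C@@]1(C)O | intermediate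
22 | 7-methylidene 3′-ketone 7′-tertiary alcohol, 3-O-triethylsilyl | C=C1CC[C@@H]2OC(C)(C)[C@@H](O[Si](CC)(CC)CC)CC[C@@]2(C)[C@@H]1CC[C@H]1[C@]2(C)CCC(=O)C(C)(C)O[C@H]2CC[C@@]1(C)O | intermediate
23 | 7′-acetate of 22, 3-O-triethylsilyl | C=C1CC[C@@H]2OC(C)(C)[C@@H](O[Si](CC)(CC)CC)CC[C@@]2(C)[C@@H]1CC[C@H]1[C@]2(C)CCC(=O)C(C)(C)O[C@H]2CC[C@@]1(C)OC(C)=O | intermediate
24 | CNP0148623.1 | C=C1CC[C@@H]2OC(C)(C)[C@@H](O)CC[C@@]2(C)[C@@H]1CC[C@H]1[C@]2(C)CCC(=O)C(C)(C)O[C@H]2CC[C@@]1(C)OC(C)=O | target

**Totals.** Total step count: 16. Longest linear sequence: 15 steps (steps 1–8, 10, 11, 12–16; step 9 is the one-step side branch to the acceptor).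

**Three steps most likely to fail**

1. Step 12 (radical fragment coupling). The primary radical may be reduced by the hydrogen donor, or the silyl radical may add to the acceptor, before cross-addition occurs at a near-equimolar fragment ratio. The fallback forms the same CH2–CH2 bond by anionic Michael addition; it sets out from monomer 15 and rejoins the route at 20. Sodium benzenesulfinate and AcOH in aqueous EtOH add to the enone of 15 to give the β-sulfonyl ketone F1, with the CH2SO2Ph group equatorial after equilibration. MeLi/CeCl3 converts this into the hydroxy sulfone F2 by the same equatorial attack as in step 11. Treatment with n-BuLi (about three equivalents, THF/HMPA, −78 °C) forms the two alkoxides and the α-sulfonyl carbanion, which adds to the exo-methylene terminus of acceptor 16 to give the γ-keto sulfone F3 (mixture at the sulfonyl carbon). Reductive desulfonylation with Na(Hg)/Na2HPO4 in MeOH/THF at −20 °C, followed by the K2CO3/MeOH equilibration of C6, delivers 20.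

2. Step 8 (oxepane closure). Attack of the hydroxyl at the secondary epoxide carbon (6-exo closure) and hydride-shift rearrangement of the protonated epoxide may compete with the 7-endo opening, and the free diol-type product may re-ionise in acid. The fallback merges ring closure with protection in a silyl-cation manifold; it sets out from hydroxy epoxide 14 and rejoins at acceptor 16. Et3SiOTf with 2,6-lutidine in MeNO2 at 0 °C activates the epoxide as a silyloxonium that opens in an SN1-like way at the tertiary carbon. The ring oxygen is delivered from the hydroxyl or its transient silyl ether, and the C3 oxygen emerges directly as the triethylsilyl ether, which cannot reopen. The monomer 15 needed for the donor branch is then obtained by treating part of 16 with HF·pyridine. No new compound arises.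

3. Step 4 (conjugate addition with Mannich trapping). Aminomethylation of the hindered enolate beside the new quaternary carbon may be slow, so that proton transfer scrambles the enolate and gives the plain ketone. The fallback separates the two events and changes the one-carbon electrophile; it sets out from 4 and 7 and rejoins at 12. The copper-catalysed addition is run with TMSCl and silyl enol ether 8 is isolated. Mukaiyama aldol reaction of 8 with aqueous formaldehyde and Yb(OTf)3 in THF gives the hydroxymethyl ketone F4. MsCl/Et3N in CH2Cl2 converts this into the mesylate F5, and DBU eliminates it to the exo-methylene ketone 12.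

**Further compounds**

F1 | step 12 | (3S,5aS,6S,9aS)-3-hydroxy-2,2,5a-trimethyl-6-[(phenylsulfonyl)methyl]octahydro-1-benzoxepin-7(2H)-one | O=C1CC[C@@H]2OC(C)(C)[C@@H](O)CC[C@@]2(C)[C@@H]1CS(=O)(=O)c1ccccc1
F2 | step 12 | (3S,5aS,6S,7R,9aS)-2,2,5a,7-tetramethyl-6-[(phenylsulfonyl)methyl]decahydro-1-benzoxepine-3,7-diol | O=S(=O)(C[C@H]1[C@]2(C)CC[C@H](O)C(C)(C)O[C@H]2CC[C@@]1(C)O)c1ccccc1
F3 | step 12 | coupled γ-keto sulfone (phenylsulfonyl on the bridge carbon next to C6′, mixture at that carbon), 3-O-triethylsilyl | O=C1CC[C@@H]2OC(C)(C)[C@@H](O[Si](CC)(CC)CC)CC[C@@]2(C)[C@@H]1CC([C@H]1[C@]2(C)CC[C@H](O)C(C)(C)O[C@H]2CC[C@@]1(C)O)S(=O)(=O)c1ccccc1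
F0 | step 8 | none | none
F4 | step 4 | (3S,4S)-4-[(tert-butyldimethylsilyl)oxy]-2-(hydroxymethyl)-3-methyl-3-(4-methylpent-3-en-1-yl)cyclohexan-1-one (C2 epimers) | OCC1C(=O)CC[C@H](O[Si](C)(C)C(C)(C)C)[C@@]1(C)CCC=C(C)C
F5 | step 4 | methanesulfonate of F4 | CS(=O)(=O)OCC1C(=O)CC[C@H](O[Si](C)(C)C(C)(C)C)[C@@]1(C)CCC=C(C)C
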